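(The runs stem from a simulated flask on assumed constants; scatter was added.)

Book the partner, not the clock: both earlier runs are flat from their first reading, so ask what each mM of partner bought.

| setting | Tuesday's | Saturday's | flask |
|---|---|---|---|
| left-handed substrate | 20 mM | 20 mM | 20 mM |
| right-handed substrate | 20 mM | 20 mM | 20 mM |
| partner | 22 mM | 33 mM | 44.0 mM |
| remark | run made earlier | run made earlier |  |
| time |  |  | 5.0 d |

| run | time / d | left-handed substrate / % | left-handed product / % | right-handed substrate / % |
|---|---|---|---|---|
| Tuesday's | 0.417 | 38.9 | 21.0 | 38.6 |
| Tuesday's | 0.625 | 39.6 | 20.5 | 38.3 |
| Tuesday's | 0.833 | 38.4 | 21.9 | 40.2 |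
| Tuesday's | 1.25 | 38.2 | 21.5 | 37.7 |
| Tuesday's | 2.00 | 40.2 | 21.5 | 38.6 |
| Tuesday's | 3.00 | 38.3 | 22.1 | 38.9 |
| Tuesday's | 5.00 | 38.2 | 21.5 | 37.6 |
| Saturday's | 0.625 | 32.7 | 33.1 | 33.4 |
| Saturday's | 1.25 | 30.7 | 30.1 | 34.5 |
| Saturday's | 2.00 | 31.9 | 31.5 | 32.1 |
| Saturday's | 3.00 | 33.9 | 31.6 | 32.7 |
| Saturday's | 4.00 | 31.8 | 30.6 | 31.6 |
| Saturday's | 5.00 | 33.3 | 30.0 | 34.0 |

(readings scatter by 1 percentage point)

- partner is single-handed; left-handed substrate and right-handed substrate are mirror images of each other, charged as a racemate, each of them at the stated concentration
- the reaction counts as stopped when no species that holds the left-handed substrate and right-handed substrate together changes by six tenths of a point or more over the second half of the time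
- the handed part of partner does not stay in what it makes, so the products of the two hands are mirror images too

* the state of affairs at 5.0 d: stopped, and by what, or still going (forward and back rates have come level / all of the left-handed substrate has reacted / the partner has run out first / it is still moving)
* share of the left-handed substrate and right-handed substrate together used up at 5.0 d
* left-handed product at 5.0 d, in percent of the left-handed substrate and right-handed substrate together charged
* right-handed substrate at 5.0 d, in percent of the left-handed substrate and right-handed substrate together charged

In Tuesday's run the two substrates stay level within the scatter, while the last reading of left-handed product, 21.5%, is about twice the 12 percentage points missing from left-handed substrate's charged half. So treat the hands as interconverting fast, as one pool T of both together. Tuesday's pool keeps 77.4% of its charge, which is 9.05 mM consumed from 22 mM of partner. Take partner as the limiting reagent, and suppose it also decays by itself, first order.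

Now compare rates at one moment. Reaction takes partner at k·T·B and decay at w·B, so B cancels. With W = w/k, the partner spent per mM of pool consumed, its price, is one plus W/T. The price climbs as T falls, and summing it gives a ledger: partner charged = pool consumed + W ln(T at start / T at end).

Tuesday's ledger gives 50.5 mM. Saturday's pool keeps 65.4%, which gives 45.2 mM. Their mean, 47.9 mM, is the waste constant: the pool at which both paths take partner equally fast.

For this flask, start from Saturday's end, where the ledger has used 34.1 mM of partner. That leaves 9.87 mM to pay at a price of 2.83. My reckoning is conversion 43.3% and right-handed substrate 28.3%.

The forecast gives the partner has run out first, conversion 46%, left-handed product 41.5% and right-handed substrate 27%, holding that “partner exhaustion stopped the reaction”, with a conversion above mine.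

The flask gives the partner has run out first, conversion 42.3%, left-handed product 40.2% and right-handed substrate 28.8%.

    partner + right-handed substrate → right-handed product (k = 1.00 × 10⁻⁴ /M/s)
    partner + left-handed substrate → left-handed product (k = 0.00190 /M/s)
    partner → decomposed reagent (k = 4.90 × 10⁻⁵ /s)
    left-handed substrate ⇌ right-handed substrate (k = 0.00240 /s)

At 5.00 d partner stands at 0% and decomposed reagent at 27.1 mM. The ledger's waste term at this conversion, with W from the readings, is 26.3 mM. For the neighbour with 26 mM of partner, step from Tuesday's end at Tuesday's price: the ledger gives conversion 27.2%. That flask gives 26.8%.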